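The flavone is cut through ring C at C4a–C4 and O1–C2. This gives phloroglucinol and an ethyl aroylacetate that already holds ring B fused to its 2,2-dimethylpyran, with the 8-OH free. Heating the two without acid acylates a ring carbon and dehydrates to the pyranone in one operation. The step exploits the 1,3,5-oxygen pattern of ring A (O1 on C8a, 5-OH, 7-OH). In phloroglucinol the carbons that become C4a, C6 and C8 are equivalent, as are the three oxygens, so no site has to be chosen. The C8 prenyl group follows by a Claisen–Cope relay from O5.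

Key step: step 4

Remark: the target has no stereocentre. The chromenol OH (later 3'-OH) is deliberately left free through steps 3 and 4: its O-acylation by the ketene reverts at the temperature of step 4, no phenol protecting group that can later be removed beside a prenyl group and a chromene is reliable in a phenol melt at 240 °C, and after ring closure it is masked together with the 7-OH in one operation.

Step 1
Reactants: 1 methyl 3,4-dihydroxybenzoate; 2 3-chloro-3-methylbut-1-yne
Product: 3 methyl 3-hydroxy-4-[(2-methylbut-3-yn-2-yl)oxy]benzoate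
Conditions: 2 (1.3 equiv), K2CO3 (1.1 equiv), KI (10 mol %), CuI (5 mol %), DMF, 60 °C, Ar
Reagents that add atoms: none
Why: Copper-assisted Williamson-type O-propargylation, in which one equivalent of K2CO3 ionises only the 4-OH (para to the ester and the more acidic of the two), the 4-phenoxide takes up the tertiary propargyl electrophile, and the bulk of the new group shields the neighbouring 3-OH from a second alkylation.

Step 2
Reactants: 3 methyl 3-hydroxy-4-[(2-methylbut-3-yn-2-yl)oxy]benzoate
Product: 5 methyl 8-hydroxy-2,2-dimethyl-2H-chromene-6-carboxylate, via allenylcatechol 4 (not isolated)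
Conditions: N,N-diethylaniline, 190 °C, Ar
Reagents that add atoms: none
Why: Aromatic propargyl Claisen rearrangement, in which the [3,3] shift can end only at the unsubstituted ortho carbon C5 (the other ortho carbon carries the OH), and rearomatisation to 4, a 1,5-hydrogen shift and an oxa-6π electrocyclisation then close the 2,2-dimethyl-2H-pyran ring.

Step 3
Reactants: 5 methyl 8-hydroxy-2,2-dimethyl-2H-chromene-6-carboxylate; 6 ethyl acetate
Product: 8 ethyl 3-(8-hydroxy-2,2-dimethyl-2H-chromen-6-yl)-3-oxopropanoate, via lithium enolate of ethyl acetate 7 (not isolated)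
Conditions: 6 (4 equiv), LiN(SiMe3)2 (5.5 equiv), THF, −78 °C; then 5, −78 → 0 °C; 1 M HCl quench
Reagents that add atoms: none
Why: Crossed Claisen condensation, in which ethyl acetate is fully enolised before 5 is added and so cannot self-condense, the surplus amide takes the phenol proton, the resulting phenoxide sits meta to the ester and does not switch it off, and deprotonation of the β-ketoester product drives the addition–elimination forward.

Step 4
Reactants: 8 ethyl 3-(8-hydroxy-2,2-dimethyl-2H-chromen-6-yl)-3-oxopropanoate; 9 phloroglucinol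
Product: 12 5,7-dihydroxy-2-(8-hydroxy-2,2-dimethyl-2H-chromen-6-yl)-4H-chromen-4-one (8-desprenyl target), via aroylketene 10 (not isolated), via β-diketone 11 (not isolated)
Conditions: anhydrous 9 (2 equiv), neat melt, no acid, 240 °C (microwave or preheated bath), 5–15 min, open vessel under Ar sweep
Reagents that add atoms: none
Why: Above about 200 °C ketoester 8 loses ethanol to give aroylketene 10 (phenol esters formed from 10, including those of the chromenol OH, revert to it at this temperature), and 10 is captured irreversibly at carbon by the very electron-rich ring of 9 to give β-diketone 11. A hydroxyl ortho to the new acyl group then closes ring C by 6-exo-trig addition to the aryl ketone carbon and loss of water, so C4a–C4 and O1–C2 are both made in this operation. The closest known reaction type is the Mentzer pyrone synthesis, the acid-free thermal condensation of phenols with β-ketoesters, which is established for phloroglucinol and ethyl aroylacetates. The step needs chemoselectivity for the flavone over the 4-arylcoumarin of a Pechmann pathway, and this is secured by leaving out every Brønsted or Lewis acid, so that the ketone is never activated for attack by a ring carbon and the ester carbon, as ketene, is the only strong electrophile. Site selectivity is not needed, because the three C–H positions of 9 and the two ortho hydroxyls of 11 are equivalent by symmetry, and a second annulation is held back by the excess of 9 and by the deactivating C4 carbonyl of 12. No stereocentre is formed, and the 2,2-dimethylchromene, itself made at 190 °C in step 2, should stand the short heating under argon.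

Step 5
Reactants: 12 5,7-dihydroxy-2-(8-hydroxy-2,2-dimethyl-2H-chromen-6-yl)-4H-chromen-4-one
Product: 13 6-(7-acetoxy-5-hydroxy-4-oxo-4H-chromen-2-yl)-2,2-dimethyl-2H-chromen-8-yl acetate (7,3'-di-O-acetate of 12)
Conditions: Ac2O (2.2 equiv), pyridine, 0 °C → rt
Reagents that add atoms: acetic anhydride, CC(=O)OC(C)=O
Why: Chemoselective O-acetylation, in which the 7-OH and the 3'-OH are ordinary phenols and are acylated quickly, whereas the 5-OH is held in a six-membered hydrogen bond to the C4 carbonyl and is left untouched by a limited amount of anhydride.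

Step 6
Reactants: 13 7,3'-di-O-acetate of 12; 14 3-methylbut-2-en-1-ol (prenol)
Product: 15 6-{7-acetoxy-5-[(3-methylbut-2-en-1-yl)oxy]-4-oxo-4H-chromen-2-yl}-2,2-dimethyl-2H-chromen-8-yl acetate (5-O-prenyl ether of 13)
Conditions: 14, PPh3, DIAD (1.5 equiv each), THF, 0 °C → rt
Reagents that add atoms: none
Why: Mitsunobu etherification, in which the only acidic OH left is the 5-OH, and it is alkylated at the primary carbon of prenol under neutral conditions that neither cleave nor shift the base-labile aryl acetates.

Step 7
Reactants: 15 5-O-prenyl ether of 13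
Product: 17 6-[7-acetoxy-5-hydroxy-8-(3-methylbut-2-en-1-yl)-4-oxo-4H-chromen-2-yl]-2,2-dimethyl-2H-chromen-8-yl acetate (8-prenyl 7,3'-diacetate), via C6 dienone 16 (not isolated)
Conditions: Eu(fod)3 (10 mol %), PhCl, 85 °C, Ar
Reagents that add atoms: none
Why: Lanthanide-catalysed para-Claisen–Cope rearrangement, in which Eu(fod)3 bound to the C4 carbonyl and O5 speeds up the [3,3] shift to C6, enolisation of 16 is slow in the aprotic medium so that a second [3,3] shift (Cope) carries the allyl unit on to C8 with normal prenyl connectivity restored, and final enolisation rebuilds ring A with its chelated 5-OH.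

Step 8
Reactants: 17 8-prenyl 7,3'-diacetate
Product: 18 5,7-dihydroxy-2-(8-hydroxy-2,2-dimethyl-2H-chromen-6-yl)-8-(3-methylbut-2-en-1-yl)-4H-chromen-4-one (target)
Conditions: K2CO3 (3 equiv), MeOH, 0 °C → rt; then 1 M HCl to pH 5
Reagents that add atoms: none
Why: Base-mediated methanolysis (transesterification) removes both aryl acetates at or below room temperature, where the prenyl group, the chromene double bond and ring C are inert and no acid is present that could cyclise the prenyl group onto the 7-OH.

Compound list
1 | methyl 3,4-dihydroxybenzoate | COC(=O)c1ccc(O)c(O)c1 | starting material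
2 | 3-chloro-3-methylbut-1-yne | CC(C)(Cl)C#C | starting material
3 | methyl 3-hydroxy-4-[(2-methylbut-3-yn-2-yl)oxy]benzoate | COC(=O)c1ccc(OC(C)(C)C#C)c(O)c1 | intermediate
4 | methyl 3,4-dihydroxy-5-(3-methylbuta-1,2-dien-1-yl)benzoate (allenylcatechol, not isolated) | COC(=O)c1cc(O)c(O)c(C=C=C(C)C)c1 | intermediate
5 | methyl 8-hydroxy-2,2-dimethyl-2H-chromene-6-carboxylate | COC(=O)c1cc(O)c2c(c1)C=CC(C)(C)O2 | intermediate
6 | ethyl acetate | CCOC(C)=O | starting material
7 | lithium enolate of ethyl acetate (not isolated) | [Li+].C=C([O-])OCC | intermediate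
8 | ethyl 3-(8-hydroxy-2,2-dimethyl-2H-chromen-6-yl)-3-oxopropanoate | CCOC(=O)CC(=O)c1cc(O)c2c(c1)C=CC(C)(C)O2 | intermediate
9 | phloroglucinol | Oc1cc(O)cc(O)c1 | starting material
10 | 3-(8-hydroxy-2,2-dimethyl-2H-chromen-6-yl)-3-oxoprop-1-en-1-one (aroylketene, not isolated) | O=C=CC(=O)c1cc(O)c2c(c1)C=CC(C)(C)O2 | intermediate
11 | 1-(8-hydroxy-2,2-dimethyl-2H-chromen-6-yl)-3-(2,4,6-trihydroxyphenyl)propane-1,3-dione (not isolated) | O=C(CC(=O)c1c(O)cc(O)cc1O)c1cc(O)c2c(c1)C=CC(C)(C)O2 | intermediate
12 | 5,7-dihydroxy-2-(8-hydroxy-2,2-dimethyl-2H-chromen-6-yl)-4H-chromen-4-one | O=c1cc(-c2cc(O)c3c(c2)C=CC(C)(C)O3)oc2cc(O)cc(O)c12 | intermediate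
13 | 6-(7-acetoxy-5-hydroxy-4-oxo-4H-chromen-2-yl)-2,2-dimethyl-2H-chromen-8-yl acetate | CC(=O)Oc1cc(O)c2c(=O)cc(-c3cc(OC(C)=O)c4c(c3)C=CC(C)(C)O4)oc2c1 | intermediate
14 | 3-methylbut-2-en-1-ol | CC(C)=CCO | starting material
15 | 6-{7-acetoxy-5-[(3-methylbut-2-en-1-yl)oxy]-4-oxo-4H-chromen-2-yl}-2,2-dimethyl-2H-chromen-8-yl acetate | CC(=O)Oc1cc(OCC=C(C)C)c2c(=O)cc(-c3cc(OC(C)=O)c4c(c3)C=CC(C)(C)O4)oc2c1 | intermediate
16 | 6-[7-acetoxy-6-(2-methylbut-3-en-2-yl)-4,5-dioxo-5,6-dihydro-4H-chromen-2-yl]-2,2-dimethyl-2H-chromen-8-yl acetate (C6 dienone, racemic transient centre at C6, not isolated) | C=CC(C)(C)C1C(=O)C2=C(C=C1OC(C)=O)OC(=CC2=O)c3cc(OC(C)=O)c4c(c3)C=CC(C)(C)O4 | intermediate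
17 | 6-[7-acetoxy-5-hydroxy-8-(3-methylbut-2-en-1-yl)-4-oxo-4H-chromen-2-yl]-2,2-dimethyl-2H-chromen-8-yl acetate | CC(C)=CCc1c(OC(C)=O)cc(O)c2c(=O)cc(-c3cc(OC(C)=O)c4c(c3)C=CC(C)(C)O4)oc12 | intermediate
18 | 5,7-dihydroxy-2-(8-hydroxy-2,2-dimethyl-2H-chromen-6-yl)-8-(3-methylbut-2-en-1-yl)-4H-chromen-4-one | CC(C)=CCc1c(O)cc(O)c2c(=O)cc(-c3cc(O)c4c(c3)C=CC(C)(C)O4)oc12 | target

Total step count: 8. Longest linear sequence: 8 (steps 1 to 8; phloroglucinol, ethyl acetate and prenol enter as bought).

Steps most likely to fail

Step 4. Three processes may go wrong: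
- Thermal ring opening of the chromene, followed by a hydrogen shift or by capture in the phenol melt.
- Hydrolysis and decarboxylation of the ketoester by the water that the ring closure releases.
- A second condensation on ring A.

The fallback sets out from 5 and comes back at 12. It builds ring C by enolate chemistry below 70 °C instead of in a melt. The phenol of 5 is capped with MOMCl and i-Pr2NEt in CH2Cl2 to give methyl 8-(methoxymethoxy)-2,2-dimethyl-2H-chromene-6-carboxylate F1. A crossed Claisen condensation of F1 with the dianion of commercial 2'-hydroxy-4',6'-bis(methoxymethoxy)acetophenone (NaH, THF, reflux) gives 1-[2-hydroxy-4,6-bis(methoxymethoxy)phenyl]-3-[8-(methoxymethoxy)-2,2-dimethyl-2H-chromen-6-yl]propane-1,3-dione F2. Warming F2 with HCl in MeOH closes the pyranone by cyclodehydration and removes the three acetals, which gives 12.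

Step 7. Two processes may go wrong:
- Early enolisation after the first shift, which would stop the relay at C6 with a reverse-prenyl group.
- Ionic loss of the prenyl group from O5.

The fallback sets out from 12 and comes back at 18. It brings the chain to C8 from O7 as an allyl group and then extends it by metathesis, with no protecting group. The most acidic phenol of 12, the 7-OH, is alkylated with one equivalent of allyl bromide (K2CO3, DMF, rt) to give 7-(allyloxy)-5-hydroxy-2-(8-hydroxy-2,2-dimethyl-2H-chromen-6-yl)-4H-chromen-4-one F3. An ortho-Claisen rearrangement (N,N-diethylaniline, 200 °C) should move the allyl group mainly to C8, as is usual for 7-allyloxychromones. This gives 8-allyl-5,7-dihydroxy-2-(8-hydroxy-2,2-dimethyl-2H-chromen-6-yl)-4H-chromen-4-one F4, and any C6 isomer is removed by chromatography. Cross-metathesis of F4 with excess 2-methylbut-2-ene (second-generation Grubbs catalyst, CH2Cl2, 40 °C) turns allyl into prenyl and gives 18. The hindered cyclic chromene alkene should stay out of the metathesis.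

Step 3. Addition to the electron-rich, phenoxide-bearing ester may be slow, so that the enolate decays on warming and conversion stays incomplete.

The fallback sets out from 5 and comes back at 8. It forms the C–C bond by decarboxylative acylation of a malonate half-ester instead of by an ester enolate. Saponification of 5 (LiOH, THF–H2O) gives 8-hydroxy-2,2-dimethyl-2H-chromene-6-carboxylic acid F5. One equivalent of carbonyldiimidazole in THF activates the carboxyl group ahead of the phenol and gives (8-hydroxy-2,2-dimethyl-2H-chromen-6-yl)(1H-imidazol-1-yl)methanone F6. F6 is added to the magnesium enolate made from potassium ethyl malonate, MgCl2 and Et3N in MeCN. Acylation with loss of CO2 gives 8 after an acidic work-up.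

Further compounds
F1 | step 4 | methyl 8-(methoxymethoxy)-2,2-dimethyl-2H-chromene-6-carboxylate | COCOc1cc(C(=O)OC)cc2C=CC(C)(C)Oc12
F2 | step 4 | 1-[2-hydroxy-4,6-bis(methoxymethoxy)phenyl]-3-[8-(methoxymethoxy)-2,2-dimethyl-2H-chromen-6-yl]propane-1,3-dione | COCOc1cc(O)c(C(=O)CC(=O)c2cc(OCOC)c3OC(C)(C)C=Cc3c2)c(OCOC)c1
F3 | step 7 | 7-(allyloxy)-5-hydroxy-2-(8-hydroxy-2,2-dimethyl-2H-chromen-6-yl)-4H-chromen-4-one | C=CCOc1cc(O)c2c(=O)cc(-c3cc(O)c4c(c3)C=CC(C)(C)O4)oc2c1
F4 | step 7 | 8-allyl-5,7-dihydroxy-2-(8-hydroxy-2,2-dimethyl-2H-chromen-6-yl)-4H-chromen-4-one | C=CCc1c(O)cc(O)c2c(=O)cc(-c3cc(O)c4c(c3)C=CC(C)(C)O4)oc12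
F5 | step 3 | 8-hydroxy-2,2-dimethyl-2H-chromene-6-carboxylic acid | OC(=O)c1cc(O)c2c(c1)C=CC(C)(C)O2
F6 | step 3 | (8-hydroxy-2,2-dimethyl-2H-chromen-6-yl)(1H-imidazol-1-yl)methanone | O=C(c1cc(O)c2c(c1)C=CC(C)(C)O2)n1ccnc1
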